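The whole route depends on cutting the C8–C11 bond of the oxolane. Numbering: cyclononadiene carbons C1–C9, where C1 bears the methylene, C3=C4 is the Z-alkene, C5 the carbinol and C8/C9 the fusion; C10 is the ring OCH2 and C11 the fully substituted ether carbon. Without that bond, C11 is only the central carbon of a 2-O-alkylglycerol with two unlike oxymethyl arms, a stereocentre available from solketal. A rhodium carbene at C8 inserts into C11–H with retention. This single operation makes C8–C11, closes the oxolane and sets C8 and C11 beside preset C9. The precursor is an acyclic α-diazo ester carrying C9 and the PMB/trityl glyceryl ether. Metathesis later closes the nine-membered ring.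

Key step: step 13

**Remarks on the chemistry**
- **Arms.** "Arm B" is the CH2O group on C11 that becomes the dienyl chain (PMB). "Arm C" is the one that ends as the ester (trityl).
- **Stereochemical bookkeeping.** In 17, C7 on C8 is trans to C1 on C9 and cis to arm C. This matches the target, which is 5S,8S,9R,11R in this numbering. (S)-Solketal etherified first on its free hydroxyl gives the correct C11.
- **Precursor design.** Arm C carries trityl and not a silyl group, because an alkoxide on the C11 oxygen next to a silyl ether invites 1,2-silyl migration during etherification. TBDPS on the C1 oxygen is then the only silyl ether, so fluoride can unmask C1 mid-route without a selectivity problem.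
- **C9.** It is set with an oxazolidinone auxiliary because the facial sense is predictable.
- **Convention.** Salts formed by simple deprotonation (alkoxides, enolates) are not numbered.
- **Assumption.** The acyl chain is read as octadecanoyl (stearoyl).

## Route

Step 1
Reactants: 1 (S)-solketal
Product: 2 (4S)-4-{[(4-methoxybenzyl)oxy]methyl}-2,2-dimethyl-1,3-dioxolane
Conditions: NaH, PMBCl, Bu4NI (cat.), DMF, 0 °C → rt
Reagents that add atoms: 4-methoxybenzyl chloride, COc1ccc(CCl)cc1
Why: Williamson ether synthesis of an unhindered primary alkoxide with a benzylic chloride, which leaves the dioxolane stereocentre (future C11) untouched.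

Step 2
Reactants: 2 PMB ether of solketal
Product: 3 (2R)-3-[(4-methoxybenzyl)oxy]propane-1,2-diol
Conditions: AcOH/H2O (4:1), 40 °C
Reagents that add atoms: none
Why: Acid-catalysed acetal hydrolysis under conditions that PMB ethers survive, with no bond to the stereocentre broken.

Step 3
Reactants: 3 PMB glycerol diol
Product: 4 (2S)-1-[(4-methoxybenzyl)oxy]-3-(trityloxy)propan-2-ol
Conditions: TrCl, Et3N, DMAP (cat.), CH2Cl2, 0 °C → rt
Reagents that add atoms: trityl chloride, ClC(c1ccccc1)(c1ccccc1)c1ccccc1
Why: Sterically governed tritylation takes only the primary hydroxyl, so the C11 hydroxyl stays free between two ether arms that cannot migrate under base.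

Step 4
Reactants: 5 (4S)-4-benzyl-1,3-oxazolidin-2-one; 6 pent-4-enoyl chloride
Product: 7 (4S)-4-benzyl-3-(pent-4-enoyl)-1,3-oxazolidin-2-one
Conditions: n-BuLi, THF, −78 °C; then 6, −78 → 0 °C
Reagents that add atoms: none
Why: N-Acylation of the lithiated Evans oxazolidinone with an acid chloride, the standard way to load the auxiliary.

Step 5
Reactants: 7 N-pentenoyl oxazolidinone
Product: 8 (4S)-4-benzyl-3-[(2R)-2-(hydroxymethyl)pent-4-enoyl]-1,3-oxazolidin-2-one
Conditions: TiCl4, i-Pr2NEt, CH2Cl2, 0 °C; then 1,3,5-trioxane, TiCl4, 0 °C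
Reagents that add atoms: 1,3,5-trioxane, C1OCOCO1
Why: Evans titanium-enolate hydroxymethylation (aldol-type addition to TiCl4-activated formaldehyde), in which the chelated Z-enolate is attacked on the face opposite the benzyl group and thereby sets C9.

Step 6
Reactants: 8 hydroxymethyl imide
Product: 9 TBDPS ether of 8 (2R)
Conditions: TBDPSCl, imidazole, DMF, rt
Reagents that add atoms: tert-butyl(chloro)diphenylsilane, CC(C)(C)[Si](Cl)(c1ccccc1)c1ccccc1
Why: Standard silylation of a primary alcohol, with imidazole too weak a base to trigger retro-aldol loss of formaldehyde or epimerisation at C9.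

Step 7
Reactants: 9 silylated imide
Product: 10 (2S)-2-{[(tert-butyldiphenylsilyl)oxy]methyl}pent-4-en-1-ol
Conditions: LiBH4, MeOH (1 equiv), Et2O, 0 °C
Reagents that add atoms: none
Why: Reductive removal of the auxiliary with LiBH4 reduces only the exocyclic imide carbonyl to the C10 carbinol and leaves C9 and the silyl ether unchanged.

Step 8
Reactants: 10 mono-silylated diol
Product: 11 (2R)-2-{[(tert-butyldiphenylsilyl)oxy]methyl}pent-4-en-1-yl triflate
Conditions: Tf2O, 2,6-lutidine, CH2Cl2, −78 °C; cold aqueous work-up, used at once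
Reagents that add atoms: triflic anhydride, O=S(=O)(OS(=O)(=O)C(F)(F)F)C(F)(F)F
Why: O-Sulfonylation with triflic anhydride and a hindered pyridine base turns the β-branched primary alcohol into a leaving group reactive enough for substitution below room temperature.

Step 9
Reactants: 4 glycerol 2-ol; 11 triflate
Product: 12 (S,S)-2-O-alkyl glycerol ether bearing the allyl group
Conditions: 4, NaH, THF, 0 °C → rt; then 11, THF, −20 °C → rt
Reagents that add atoms: none
Why: Williamson etherification (SN2 at primary C10), in which the alkoxide of 4 carries only benzyl-type and trityl ethers so that nothing can migrate to the C11 oxygen and neither stereocentre takes part.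

Step 10
Reactants: 12 allyl glyceryl ether
Product: 13 (3S)-aldehyde (C7 = CHO)
Conditions: OsO4 (cat.), NaIO4, 2,6-lutidine, dioxane/H2O (3:1), rt
Reagents that add atoms: sodium periodate, [Na+].[O-]I(=O)(=O)=O (terminal source of the carbonyl oxygen, relayed by OsO4)
Why: Lemieux–Johnson cleavage (catalytic dihydroxylation, then periodate glycol fission) removes the terminal CH2 of the only alkene and, unlike ozone, spares the electron-rich PMB ring.

Step 11
Reactants: 13 aldehyde
Product: 14 methyl (3S)-ester
Conditions: NIS, K2CO3, MeOH, rt, dark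
Reagents that add atoms: methanol, CO
Why: Oxidative esterification, in which the methanol hemiacetal of the aldehyde is oxidised by the hypoiodite formed from NIS to give the methyl ester directly under mildly basic conditions.

Step 12
Reactants: 14 methyl ester
Product: 16 methyl (3S)-2-diazo ester tethered to the (2S)-glyceryl ether, via α-trifluoroacetyl ester 15 (not isolated)
Conditions: LiHMDS, THF, −78 °C; CF3CO2CH2CF3; then MsN3, Et3N, H2O (1 equiv), MeCN, rt
Reagents that add atoms: 2,2,2-trifluoroethyl trifluoroacetate, FC(F)(F)COC(=O)C(F)(F)F (atoms kept only in 15); methanesulfonyl azide, CS(=O)(=O)N=[N+]=[N-]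
Why: Detrifluoroacetylative diazo transfer (Claisen activation, then Regitz-type transfer), in which the ester enolate is first trifluoroacetylated so that the sulfonyl azide can react at C8 and loss of the trifluoroacetyl group delivers the diazo ester without touching C9.

Step 13
Reactants: 16 α-diazo ester
Product: 17 methyl (2S,3S,4S)-4-{[(tert-butyldiphenylsilyl)oxy]methyl}-2-{[(4-methoxybenzyl)oxy]methyl}-2-[(trityloxy)methyl]oxolane-3-carboxylate
Conditions: Rh2(O2CCPh3)4 (1 mol %), CH2Cl2, −78 → −20 °C, slow addition of 16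
Reagents that add atoms: none
Why: Loss of N2 from 16 at the dirhodium core gives an electrophilic carbene at C8, which takes up the C11–H bond through a concerted three-centre, hydride-like transition state; this is the well-known Rh(II)-catalysed intramolecular 1,5 C–H insertion of an α-diazo carbonyl compound next to an ether oxygen. The ring closes in the favoured five-membered mode (C8–C9–C10–O–C11) through a chair-like array that counts the migrating hydrogen. C11 keeps its configuration because the new C–C bond forms on the face that held the hydrogen, so the solketal-derived centre becomes the fully substituted one. C8 is set by preset C9, whose silyloxymethyl group sits pseudo-equatorial and places the ester trans to it, and because C8 stays enolisable a minor cis epimer can be equilibrated with NaOMe/MeOH. Selectivity is needed against the 1,2-hydride shift from C9 and against 1,6-insertion into the arm CH2 groups: the tertiary, oxygen-activated C11–H and the 1,5 geometry favour the wanted site, the C1 branch offers only O–Si at its 1,5 position, no alkene is present, and bulky triphenylacetate ligands at low temperature hold back hydride migration.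

Step 14
Reactants: 17 oxolane ester
Product: 18 (2S,3S,4S)-oxolane-3-carbaldehyde (C7 = CHO)
Conditions: DIBAL-H (1.1 equiv), CH2Cl2, −78 °C; MeOH, then Rochelle salt
Reagents that add atoms: none
Why: Partial ester reduction with DIBAL-H, in which the aluminium hemiacetal of this hindered ester persists at −78 °C and collapses to the aldehyde only on work-up, while the trans C8 configuration is also the more stable one.

Step 15
Reactants: 18 aldehyde
Product: 19 (2S,3S,4S)-3-ethenyl oxolane (C7=C6)
Conditions: MePPh3Br, KHMDS, THF, 0 °C; then 18, −78 → 0 °C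
Reagents that add atoms: methyltriphenylphosphonium bromide, C[P+](c1ccccc1)(c1ccccc1)c1ccccc1.[Br-]
Why: Wittig methylenation with the small unstabilised ylide converts the hindered aldehyde into the vinyl group faster than it enolises.

Step 16
Reactants: 20 but-2-yn-1-ol
Product: 22 (Z)-3-iodobut-2-en-1-ol, via cyclic alkenylalanate 21 (not isolated)
Conditions: Red-Al, Et2O, 0 °C → rt; then I2, THF, −78 °C
Reagents that add atoms: sodium bis(2-methoxyethoxy)aluminium hydride, [Na+].[AlH2-](OCCOC)OCCOC (atoms kept only in 21); iodine, II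
Why: Hydroxyl-directed trans-hydroalumination of the propargylic alcohol places aluminium on the distal carbon in a five-membered ring, and iodinolysis with retention gives the Z-iodoalkene as one regio- and stereoisomer.

Step 17
Reactants: 19 vinyl oxolane; 22 (Z)-3-iodobut-2-en-1-ol
Product: 24 (Z)-trisubstituted allylic alcohol (C6 cis to C3H2OH), via B-alkyl-9-BBN 23 (not isolated)
Conditions: 9-BBN, THF, rt; then 22, PdCl2(dppf) (5 mol %), AsPh3, Cs2CO3, DMF/H2O, rt
Reagents that add atoms: 9-borabicyclo[3.3.1]nonane, B1C2CCCC1CCC2 (atoms kept only in 23)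
Why: Hydroboration followed by B-alkyl Suzuki–Miyaura coupling, in which 9-BBN adds to the terminus of the only alkene and the sp3–sp2 coupling keeps the iodoalkene geometry and tolerates the free allylic hydroxyl.

Step 18
Reactants: 24 (Z)-allylic alcohol
Product: 25 (4R,5S)-2,3-epoxy alcohol
Conditions: Ti(Oi-Pr)4 (10 mol %), D-(−)-DET (12 mol %), t-BuOOH, 4 Å MS, CH2Cl2, −20 °C
Reagents that add atoms: tert-butyl hydroperoxide, CC(C)(C)OO
Why: Sharpless asymmetric epoxidation, in which reagent control by D-(−)-tartrate on this nerol-type Z-allylic alcohol delivers oxygen to the face that makes C5 S (C4 R), independent of the remote oxolane centres.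

Step 19
Reactants: 25 epoxy alcohol
Product: 26 epoxy iodide
Conditions: I2, PPh3, imidazole, THF, 0 °C
Reagents that add atoms: iodine, II
Why: Garegg–Samuelsson (Appel-type) iodination replaces the primary hydroxyl by SN2 under buffered conditions that leave the epoxide and the trityl ether alone.

Step 20
Reactants: 26 epoxy iodide
Product: 27 (5S)-tertiary vinyl carbinol
Conditions: n-BuLi, THF, −78 °C
Reagents that add atoms: none
Why: Iodine–lithium exchange followed at once by β-elimination opens the epoxide (reductive 1,3-transposition of a 2,3-epoxy alcohol), so the C5–O bond and its configuration are kept and C4=C3 becomes a vinyl group.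

Step 21
Reactants: 27 vinyl carbinol
Product: 28 diol (C1–OH free)
Conditions: TBAF, THF, 0 °C → rt
Reagents that add atoms: none
Why: Fluoride-induced desilylation, in which TBDPS is the only silyl ether present so that C1–OH is released without any selectivity issue.

Step 22
Reactants: 28 diol
Product: 29 C1 aldehyde
Conditions: Dess–Martin periodinane, NaHCO3, CH2Cl2, 0 °C → rt
Reagents that add atoms: none
Why: Dess–Martin oxidation under bicarbonate buffer touches only the primary alcohol, since the tertiary C5 hydroxyl cannot be oxidised, and is mild enough for a β-alkoxy aldehyde.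

Step 23
Reactants: 29 aldehyde
Product: 30 homoallylic alcohol (C1 epimers)
Conditions: allylMgBr (2.5 equiv), Et2O/THF, −78 °C
Reagents that add atoms: allylmagnesium bromide, C=CC[Mg]Br
Why: Grignard 1,2-addition at low temperature brings in C2 and C3 (one equivalent is spent on the C5 hydroxyl), and the new C1 carbinol centre is erased in the next step.

Step 24
Reactants: 30 homoallylic alcohol
Product: 31 allyl ketone (β,γ-enone)
Conditions: Dess–Martin periodinane, NaHCO3, CH2Cl2, 0 °C
Reagents that add atoms: none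
Why: Buffered Dess–Martin oxidation gives the β,γ-unsaturated ketone without the acid or base that would move the alkene into conjugation.

Step 25
Reactants: 31 allyl ketone
Product: 32 tertiary β-hydroxysilane diene (C1 epimers)
Conditions: TMSCH2Li, CeCl3, THF, −78 °C
Reagents that add atoms: (trimethylsilyl)methyllithium, [Li]C[Si](C)(C)C
Why: Organocerium 1,2-addition (first half of a Peterson olefination), in which the nearly non-basic reagent adds to the readily enolisable ketone, and stopping at the β-hydroxysilane keeps a 1,1-disubstituted alkene, which could close a seven-membered ring with C4, out of the metathesis step.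

Step 26
Reactants: 32 diene
Product: 33 (Z)-cyclononene β-hydroxysilane
Conditions: Grubbs II (10 mol %), 1,4-benzoquinone (20 mol %), CH2Cl2 (1 mM), reflux
Reagents that add atoms: none
Why: Ring-closing metathesis of the only two alkenes, both monosubstituted and one activated by the free allylic C5 hydroxyl, should give C3=C4 as the Z isomer because that is the less strained geometry in a nine-membered ring, with loss of ethene driving closure.

Step 27
Reactants: 33 β-hydroxysilane
Product: 34 methylene cyclononadiene (PMB and trityl in place)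
Conditions: KH, THF, 0 °C → rt
Reagents that add atoms: none
Why: Base-induced Peterson elimination, in which the potassium alkoxide at C1 attacks silicon and syn-elimination gives the exocyclic methylene from either C1 epimer.

Step 28
Reactants: 34 PMB ether
Product: 35 arm-B primary alcohol
Conditions: DDQ, CH2Cl2/pH 7 buffer (10:1), 0 °C
Reagents that add atoms: none
Why: Oxidative PMB cleavage by DDQ (hydride abstraction from the electron-rich benzylic position, then hydrolysis) in cold buffered medium, which trityl ethers, the tertiary alcohol and isolated alkenes tolerate.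

Step 29
Reactants: 35 alcohol
Product: 36 arm-B aldehyde (C12 = CHO)
Conditions: Dess–Martin periodinane, NaHCO3, CH2Cl2, 0 °C → rt
Reagents that add atoms: none
Why: Dess–Martin oxidation to an aldehyde that has no α-hydrogen, so C11 cannot epimerise.

Step 30
Reactants: 36 aldehyde
Product: 37 (E)-iodoalkene (C12=C13)
Conditions: CrCl2, CHI3, THF/dioxane, 0 °C → rt
Reagents that add atoms: iodoform, IC(I)I
Why: Takai olefination, in which the gem-dichromium reagent from iodoform adds to the aldehyde and elimination gives the E-iodoalkene, a preference reinforced by the bulky quaternary C11.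

Step 31
Reactants: 37 trityl ether
Product: 38 arm-C primary alcohol
Conditions: CSA (0.1 equiv), MeOH/CH2Cl2 (1:1), 0 °C
Reagents that add atoms: none
Why: Acid-catalysed solvolysis of the trityl ether through the very stable trityl cation needs only catalytic acid at 0 °C, which the tertiary allylic alcohol and the iodoalkene should survive, and it is done before the acid-labile dienyl ether exists.

Step 32
Reactants: 38 alcohol; 39 stearic acid
Product: 40 stearate of the iodoalkene
Conditions: EDC·HCl, DMAP (cat.), CH2Cl2, rt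
Reagents that add atoms: none
Why: Steglich-type esterification acylates the primary hydroxyl, whereas the tertiary C5 hydroxyl is too hindered to react.

Step 33
Reactants: 40 iodoalkene stearate; 41 2-methylprop-1-enylboronic acid pinacol ester
Product: 42 target CNP0274030.1
Conditions: Pd(PPh3)4 (5 mol %), K3PO4 (aq), THF, rt → 40 °C
Reagents that add atoms: none
Why: Suzuki–Miyaura sp2–sp2 coupling with retention of the E geometry completes the diene under mild phosphate base that the hindered stearate and the free tertiary alcohol tolerate.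

## Compound list

1 | (S)-solketal, [(4S)-2,2-dimethyl-1,3-dioxolan-4-yl]methanol | OC[C@H]1COC(C)(C)O1 | starting material
2 | (4S)-4-{[(4-methoxybenzyl)oxy]methyl}-2,2-dimethyl-1,3-dioxolane | COc1ccc(COC[C@H]2COC(C)(C)O2)cc1 | intermediate
3 | (2R)-3-[(4-methoxybenzyl)oxy]propane-1,2-diol | COc1ccc(COC[C@H](O)CO)cc1 | intermediate
4 | (2S)-1-[(4-methoxybenzyl)oxy]-3-(trityloxy)propan-2-ol | COc1ccc(COC[C@H](O)COC(c2ccccc2)(c2ccccc2)c2ccccc2)cc1 | intermediate
5 | (4S)-4-benzyl-1,3-oxazolidin-2-one | O=C1N[C@@H](Cc2ccccc2)CO1 | starting material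
6 | pent-4-enoyl chloride | C=CCCC(=O)Cl | starting material
7 | (4S)-4-benzyl-3-(pent-4-enoyl)-1,3-oxazolidin-2-one | C=CCCC(=O)N1[C@@H](Cc2ccccc2)COC1=O | intermediate
8 | (4S)-4-benzyl-3-[(2R)-2-(hydroxymethyl)pent-4-enoyl]-1,3-oxazolidin-2-one | C=CC[C@H](CO)C(=O)N1[C@@H](Cc2ccccc2)COC1=O | intermediate
9 | (4S)-4-benzyl-3-[(2R)-2-{[(tert-butyldiphenylsilyl)oxy]methyl}pent-4-enoyl]-1,3-oxazolidin-2-one | C=CC[C@H](CO[Si](c1ccccc1)(c1ccccc1)C(C)(C)C)C(=O)N1[C@@H](Cc2ccccc2)COC1=O | intermediate
10 | (2S)-2-{[(tert-butyldiphenylsilyl)oxy]methyl}pent-4-en-1-ol | C=CC[C@H](CO[Si](c1ccccc1)(c1ccccc1)C(C)(C)C)CO | intermediate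
11 | (2R)-2-{[(tert-butyldiphenylsilyl)oxy]methyl}pent-4-en-1-yl trifluoromethanesulfonate | C=CC[C@H](CO[Si](c1ccccc1)(c1ccccc1)C(C)(C)C)COS(=O)(=O)C(F)(F)F | intermediate
12 | (2S)-2-{[(2S)-2-{[(tert-butyldiphenylsilyl)oxy]methyl}pent-4-en-1-yl]oxy}-1-[(4-methoxybenzyl)oxy]-3-(trityloxy)propane | C=CC[C@H](CO[Si](c1ccccc1)(c1ccccc1)C(C)(C)C)CO[C@@H](COCc1ccc(OC)cc1)COC(c1ccccc1)(c1ccccc1)c1ccccc1 | intermediate
13 | (3S)-4-[(tert-butyldiphenylsilyl)oxy]-3-[({(2S)-1-[(4-methoxybenzyl)oxy]-3-(trityloxy)propan-2-yl}oxy)methyl]butanal | O=CC[C@H](CO[Si](c1ccccc1)(c1ccccc1)C(C)(C)C)CO[C@@H](COCc1ccc(OC)cc1)COC(c1ccccc1)(c1ccccc1)c1ccccc1 | intermediate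
14 | methyl (3S)-4-[(tert-butyldiphenylsilyl)oxy]-3-[({(2S)-1-[(4-methoxybenzyl)oxy]-3-(trityloxy)propan-2-yl}oxy)methyl]butanoate | COC(=O)C[C@H](CO[Si](c1ccccc1)(c1ccccc1)C(C)(C)C)CO[C@@H](COCc1ccc(OC)cc1)COC(c1ccccc1)(c1ccccc1)c1ccccc1 | intermediate
15 | 2-(trifluoroacetyl) derivative of 14 (C8 epimers, largely enolised) | COC(=O)C(C(=O)C(F)(F)F)[C@H](CO[Si](c1ccccc1)(c1ccccc1)C(C)(C)C)CO[C@@H](COCc1ccc(OC)cc1)COC(c1ccccc1)(c1ccccc1)c1ccccc1 | intermediate
16 | methyl (3S)-2-diazo-4-[(tert-butyldiphenylsilyl)oxy]-3-[({(2S)-1-[(4-methoxybenzyl)oxy]-3-(trityloxy)propan-2-yl}oxy)methyl]butanoate | COC(=O)C(=[N+]=[N-])[C@H](CO[Si](c1ccccc1)(c1ccccc1)C(C)(C)C)CO[C@@H](COCc1ccc(OC)cc1)COC(c1ccccc1)(c1ccccc1)c1ccccc1 | intermediate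
17 | methyl (2S,3S,4S)-4-{[(tert-butyldiphenylsilyl)oxy]methyl}-2-{[(4-methoxybenzyl)oxy]methyl}-2-[(trityloxy)methyl]oxolane-3-carboxylate | COC(=O)[C@H]1[C@H](CO[Si](c2ccccc2)(c2ccccc2)C(C)(C)C)CO[C@@]1(COCc2ccc(OC)cc2)COC(c2ccccc2)(c2ccccc2)c2ccccc2 | intermediate
18 | (2S,3S,4S)-oxolane-3-carbaldehyde with the substituents of 17 | O=C[C@H]1[C@H](CO[Si](c2ccccc2)(c2ccccc2)C(C)(C)C)CO[C@@]1(COCc2ccc(OC)cc2)COC(c2ccccc2)(c2ccccc2)c2ccccc2 | intermediate
19 | (2S,3S,4S)-3-ethenyl oxolane with the substituents of 17 | C=C[C@H]1[C@H](CO[Si](c2ccccc2)(c2ccccc2)C(C)(C)C)CO[C@@]1(COCc2ccc(OC)cc2)COC(c2ccccc2)(c2ccccc2)c2ccccc2 | intermediate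
20 | but-2-yn-1-ol | CC#CCO | starting material
21 | sodium 2,2-bis(2-methoxyethoxy)-3-methyl-1-oxa-2-aluminatacyclopent-3-ene | CC1=CCO[Al-]1(OCCOC)OCCOC.[Na+] | intermediate
22 | (Z)-3-iodobut-2-en-1-ol | C/C(I)=C/CO | intermediate
23 | 9-[2-(oxolan-3-yl)ethyl]-9-BBN derived from 19 (boron on C6) | C(CB1C2CCCC1CCC2)[C@H]3[C@H](CO[Si](c4ccccc4)(c4ccccc4)C(C)(C)C)CO[C@@]3(COCc4ccc(OC)cc4)COC(c4ccccc4)(c4ccccc4)c4ccccc4 | intermediate
24 | (2Z)-3-methyl-5-(oxolan-3-yl)pent-2-en-1-ol, oxolane as in 17 | OC/C=C(/C)CC[C@H]1[C@H](CO[Si](c2ccccc2)(c2ccccc2)C(C)(C)C)CO[C@@]1(COCc2ccc(OC)cc2)COC(c2ccccc2)(c2ccccc2)c2ccccc2 | intermediate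
25 | (C4 R, C5 S)-cis-epoxy alcohol of 24 | OC[C@H]1O[C@@]1(C)CC[C@H]2[C@H](CO[Si](c3ccccc3)(c3ccccc3)C(C)(C)C)CO[C@@]2(COCc3ccc(OC)cc3)COC(c3ccccc3)(c3ccccc3)c3ccccc3 | intermediate
26 | epoxy iodide (C3–I) from 25 | IC[C@H]1O[C@@]1(C)CC[C@H]2[C@H](CO[Si](c3ccccc3)(c3ccccc3)C(C)(C)C)CO[C@@]2(COCc3ccc(OC)cc3)COC(c3ccccc3)(c3ccccc3)c3ccccc3 | intermediate
27 | (C5 S)-3-methyl-5-(oxolan-3-yl)pent-1-en-3-ol, oxolane as in 17 | C=C[C@@](C)(O)CC[C@H]1[C@H](CO[Si](c2ccccc2)(c2ccccc2)C(C)(C)C)CO[C@@]1(COCc2ccc(OC)cc2)COC(c2ccccc2)(c2ccccc2)c2ccccc2 | intermediate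
28 | diol: 27 with free C1–OH | C=C[C@@](C)(O)CC[C@H]1[C@H](CO)CO[C@@]1(COCc2ccc(OC)cc2)COC(c2ccccc2)(c2ccccc2)c2ccccc2 | intermediate
29 | C1 aldehyde (oxolane-4-carbaldehyde) | C=C[C@@](C)(O)CC[C@H]1[C@H](C=O)CO[C@@]1(COCc2ccc(OC)cc2)COC(c2ccccc2)(c2ccccc2)c2ccccc2 | intermediate
30 | C1 homoallylic alcohol (C1 epimers) | C=C[C@@](C)(O)CC[C@H]1[C@H](C(O)CC=C)CO[C@@]1(COCc2ccc(OC)cc2)COC(c2ccccc2)(c2ccccc2)c2ccccc2 | intermediate
31 | C1 allyl ketone | C=C[C@@](C)(O)CC[C@H]1[C@H](C(=O)CC=C)CO[C@@]1(COCc2ccc(OC)cc2)COC(c2ccccc2)(c2ccccc2)c2ccccc2 | intermediate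
32 | C1 tertiary carbinol bearing allyl and CH2SiMe3 (C1 epimers) | C=C[C@@](C)(O)CC[C@H]1[C@H](C(O)(CC=C)C[Si](C)(C)C)CO[C@@]1(COCc2ccc(OC)cc2)COC(c2ccccc2)(c2ccccc2)c2ccccc2 | intermediate
33 | oxolane-fused (3Z)-cyclononene-1,5-diol with CH2SiMe3 on C1 (C1 epimers, C5 S) | C[Si](C)(C)CC1(O)C/C=C\[C@@](C)(O)CC[C@H]2[C@H]1CO[C@@]2(COCc3ccc(OC)cc3)COC(c3ccccc3)(c3ccccc3)c3ccccc3 | intermediate
34 | 1-methylene-(3Z)-cyclononen-5-ol fused to the oxolane, arm B OPMB, arm C OTr | C=C1C/C=C\[C@@](C)(O)CC[C@H]2[C@H]1CO[C@@]2(COCc3ccc(OC)cc3)COC(c3ccccc3)(c3ccccc3)c3ccccc3 | intermediate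
35 | 34 with arm B as CH2OH | C=C1C/C=C\[C@@](C)(O)CC[C@H]2[C@H]1CO[C@@]2(CO)COC(c3ccccc3)(c3ccccc3)c3ccccc3 | intermediate
36 | 34 with arm B as CHO | C=C1C/C=C\[C@@](C)(O)CC[C@H]2[C@H]1CO[C@@]2(C=O)COC(c3ccccc3)(c3ccccc3)c3ccccc3 | intermediate
37 | (E)-2-iodoethenyl compound, arm C OTr | C=C1C/C=C\[C@@](C)(O)CC[C@H]2[C@H]1CO[C@@]2(/C=C/I)COC(c3ccccc3)(c3ccccc3)c3ccccc3 | intermediate
38 | (E)-2-iodoethenyl compound, arm C CH2OH | C=C1C/C=C\[C@@](C)(O)CC[C@H]2[C@H]1CO[C@@]2(/C=C/I)CO | intermediate
39 | stearic acid | CCCCCCCCCCCCCCCCCC(=O)O | starting material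
40 | (E)-2-iodoethenyl compound, arm C stearate | C=C1C/C=C\[C@@](C)(O)CC[C@H]2[C@H]1CO[C@@]2(/C=C/I)COC(=O)CCCCCCCCCCCCCCCCC | intermediate
41 | 4,4,5,5-tetramethyl-2-(2-methylprop-1-en-1-yl)-1,3,2-dioxaborolane | CC(C)=CB1OC(C)(C)C(C)(C)O1 | starting material
42 | CNP0274030.1 (5S,8S,9R,11R; 3Z; 12E) | C=C1C/C=C\[C@@](C)(O)CC[C@H]2[C@H]1CO[C@@]2(/C=C/C=C(C)C)COC(=O)CCCCCCCCCCCCCCCCC | target

## Step count and risks

Total step count: 33.
Longest linear sequence: 29 steps (from 5 and 6 through steps 4–15 and 17–33 to 42).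

**1. Step 13.**
- What may go wrong: migration of the tertiary hydrogen on C9 to the carbene carbon may outrun insertion, and site selectivity may leak to the arm methylenes.
- Fallback (sets out from 14, comes back at 17): tie C7 and the C1 oxygen into a ring before the carbene is made. TBAF frees the C1 hydroxyl of 14, which lactonises to the γ-butyrolactone F1. Trifluoroacetylation (LiHMDS, CF3CO2CH2CF3) to the α-trifluoroacetyl lactone F2 and treatment with MsN3/Et3N give the α-diazo lactone F3.
- In a five-membered cyclic diazo carbonyl compound the β C–H bond is held out of line with the empty carbene orbital, so tertiary hydride migration is much slower. Rh2(OAc)4-catalysed 1,5-insertion of β-(alkoxymethyl)-α-diazo-γ-butyrolactones next to the ether oxygen is the established entry to furofuranones. It should give the cis-fused bicyclic lactone F4, again with retention at C11.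
- NaOMe/MeOH opens F4 and equilibrates C8. Only the trans hydroxy ester F5 cannot relactonise, and TBDPSCl/imidazole converts it into 17, while unchanged F4 is recycled.

**2. Step 26.**
- What may go wrong: oligomerisation by cross-metathesis may outpace closure of the strained nine-membered ring, and the closure is reversible under ethene.
- Fallback (sets out from 31, comes back at 33): move the closure one stage earlier and give it a thermodynamic trap. Metathesis of keto alcohol 31 (Hoveyda–Grubbs II, benzoquinone, high dilution) would give the cyclononenone F6. Its C5 hydroxyl can add across the ring to the C1 carbonyl, forming the six-membered dihydropyran bridge of the transannular hemiketal F7. This withdraws the closed ring from the metathesis equilibrium.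
- Excess TMSCH2Li/CeCl3 then opens F7 through its alkoxide and adds to C1 to give 33.

**3. Step 9.**
- What may go wrong: substitution at the β-branched C10 by a crowded secondary alkoxide may be too slow, so that elimination or decay of the triflate takes over.
- Fallback (sets out from 10 and 3, comes back at 12): build the ether by acetal formation and regioselective reductive opening instead of SN2. Buffered Dess–Martin oxidation of 10 gives the aldehyde F8, and condensation with diol 3 (PPTS, MgSO4, CH2Cl2) gives the 1,3-dioxolane F9 (epimers at C10, of no consequence).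
- DIBAL-H binds the less hindered primary oxygen and cleaves that C–O bond. This leaves the C10–O–C11 secondary ether and the free primary alcohol F10. Tritylation as in step 3 gives 12.

## Further compounds

F1 | step 13 | γ-butyrolactone (C7 acylates the C1 oxygen) bearing the glyceryloxymethyl group on C9 | O=C1C[C@@H](CO[C@@H](COCc2ccc(OC)cc2)COC(c2ccccc2)(c2ccccc2)c2ccccc2)CO1
F2 | step 13 | α-trifluoroacetyl lactone (C8 epimers, enolised) | O=C1C(C(=O)C(F)(F)F)[C@@H](CO[C@@H](COCc2ccc(OC)cc2)COC(c2ccccc2)(c2ccccc2)c2ccccc2)CO1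
F3 | step 13 | α-diazo lactone | O=C1C(=[N+]=[N-])[C@@H](CO[C@@H](COCc2ccc(OC)cc2)COC(c2ccccc2)(c2ccccc2)c2ccccc2)CO1
F4 | step 13 | cis-fused 3,7-dioxabicyclo[3.3.0]octan-2-one (C8 epimeric to 17, C11 retained) | O=C1OC[C@@H]2CO[C@@](COCc3ccc(OC)cc3)(COC(c3ccccc3)(c3ccccc3)c3ccccc3)[C@H]12
F5 | step 13 | trans hydroxy ester (17 without TBDPS) | COC(=O)[C@H]1[C@H](CO)CO[C@@]1(COCc2ccc(OC)cc2)COC(c2ccccc2)(c2ccccc2)c2ccccc2
F6 | step 26 | (3Z)-5-hydroxy-5-methylcyclononen-1-one fused to the oxolane | O=C1C/C=C\[C@@](C)(O)CC[C@H]2[C@H]1CO[C@@]2(COCc3ccc(OC)cc3)COC(c3ccccc3)(c3ccccc3)c3ccccc3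
F7 | step 26 | transannular hemiketal (oxygen bridge C1–O–C5) | O[C@@]12C/C=C\[C@@](C)(O1)CC[C@H]3[C@H]2CO[C@@]3(COCc4ccc(OC)cc4)COC(c4ccccc4)(c4ccccc4)c4ccccc4
F8 | step 9 | 2-{[(tert-butyldiphenylsilyl)oxy]methyl}pent-4-enal, C9 as in 10 | C=CC[C@H](CO[Si](c1ccccc1)(c1ccccc1)C(C)(C)C)C=O
F9 | step 9 | 2-substituted 4-{[(4-methoxybenzyl)oxy]methyl}-1,3-dioxolane (C10 epimers) | C=CC[C@H](CO[Si](c1ccccc1)(c1ccccc1)C(C)(C)C)C1OC[C@H](COCc2ccc(OC)cc2)O1
F10 | step 9 | 12 with arm C as free CH2OH | C=CC[C@H](CO[Si](c1ccccc1)(c1ccccc1)C(C)(C)C)CO[C@@H](COCc1ccc(OC)cc1)CO
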